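**Retrosynthetic overview**
- C–N bond last: isopentylamine replaces the methoxy group of a 2-hydroxy-5-methoxyquinone. The quinone is unmasked from a 2,3,5,6-tetramethoxyphenyl group by oxidative demethylation and mono-saponification.
- The exocyclic methylene comes from the ring ketone by titanium methylidene transfer.
- The side-chain CH2–C(Me)= bond is made by B-alkyl Suzuki coupling of a 2-vinyl ketone (after hydroboration) with an (E)-vinyl iodide, itself made from an aryl-butyne by hydrozirconation and iodinolysis.
- Key bond, quaternary carbon to vinyl: an α-chloro ketone serves as an α-keto cation equivalent. Vinyl Grignard adds to the carbonyl and the vinyl group then shifts 1,2 with inversion at the C–Cl carbon, which places it cis to the secondary methyl.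
- No ring is formed. The cyclohexane is bought as cis-2,6-dimethylcyclohexanone (desymmetrised with a chiral lithium amide, then chlorinated anti to the methyl) and the six-membered quinone ring as 1,2,4,5-tetramethoxybenzene.

Assumption: pure cis-2,6-dimethylcyclohexanone is taken as available by fractionation of the commercial cis/trans mixture, and the (R,R)-amide is taken to give the (6R)-enol ether; if the sense of induction is the reverse, the (S,S)-amide is used and nothing else changes.

**Step 1**
Reactants: 1 cis-2,6-dimethylcyclohexan-1-one (meso, 2R,6S)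
Product: 3 trimethyl{[(6R)-2,6-dimethylcyclohex-1-en-1-yl]oxy}silane, via lithium enolate 2 (not isolated)
Conditions: lithium (R,R)-bis(1-phenylethyl)amide (from the amine and n-BuLi), TMSCl (in situ quench), THF, −100 °C
Reagents that add atoms: chlorotrimethylsilane C[Si](C)(C)Cl
Why: Enantioselective deprotonation of a meso ketone (Simpkins–Koga desymmetrisation): the chiral lithium amide removes one of the two enantiotopic α-protons and the enolate is silylated as it forms, so the untouched α-carbon becomes the 6R stereocentre (the future secondary-methyl centre), expected in about 90% ee at this temperature.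

**Step 2**
Reactants: 3 trimethyl{[(6R)-2,6-dimethylcyclohex-1-en-1-yl]oxy}silane
Product: 4 (2R,6R)-2-chloro-2,6-dimethylcyclohexan-1-one
Conditions: NCS, NaHCO3, THF, −78 → 0 °C
Reagents that add atoms: N-chlorosuccinimide O=C1CCC(=O)N1Cl
Why: Electrophilic α-chlorination of a silyl enol ether: allylic 1,2-strain holds the C6 methyl pseudoaxial, so Cl+ adds to C2 from the opposite face and gives the 2R chloride (Cl trans to the C6 methyl), which is also the thermodynamically favoured diastereomer (axial Cl, both methyls equatorial).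

**Step 3**
Reactants: 4 (2R,6R)-2-chloro-2,6-dimethylcyclohexan-1-one; 5 vinylmagnesium bromide
Product: 7 (2R,6R)-2-ethenyl-2,6-dimethylcyclohexan-1-one, via chlorohydrin magnesium alkoxide 6 (not isolated)
Conditions: 5 (1.05 equiv), THF, −78 → 0 °C; then toluene, 50 °C
Reagents that add atoms: none
Why: Proposed new method: the α-chloro ketone acts as an α-keto cation (enolonium) equivalent – the Grignard reagent adds to the carbonyl anti to the axial C–Cl bond (polar Felkin–Anh/Cornforth control), which places the vinyl group trans-diaxial to chlorine, and on warming the magnesium alkoxide pushes this antiperiplanar vinyl group from C1 to C2 with loss of chloride and inversion at C2 (the oxygen is gauche to chlorine, so no epoxide can form), so the vinyl group ends cis to the C6 methyl (2R), the opposite outcome to enolate alkylation; the closest known reaction type is the Tiffeneau-type semipinacol rearrangement of halohydrin magnesium salts (α-chloro ketone plus Grignard reagent to α-substituted ketone).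

**Step 4**
Reactants: 8 1,2,4,5-tetramethoxybenzene; 9 1-bromobut-2-yne
Product: 11 3-(but-2-yn-1-yl)-1,2,4,5-tetramethoxybenzene, via aryllithium 10 (not isolated)
Conditions: n-BuLi, TMEDA, THF, 0 °C; then 9, −78 → 23 °C
Reagents that add atoms: none
Why: Directed ortho-lithiation at the position flanked by two methoxy groups, then SN2 alkylation of the aryllithium by the primary propargylic bromide (no copper, which would favour the SN2′ allene); no stereocentre is formed.

**Step 5**
Reactants: 11 3-(but-2-yn-1-yl)-1,2,4,5-tetramethoxybenzene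
Product: 13 3-[(2E)-3-iodobut-2-en-1-yl]-1,2,4,5-tetramethoxybenzene, via alkenylzirconocene chloride 12 (not isolated)
Conditions: Cp2Zr(H)Cl (1.5 equiv), THF, 40 °C; then I2, 0 °C
Reagents that add atoms: iodine II
Why: Schwartz hydrozirconation (syn addition of Zr–H, with the excess reagent equilibrating zirconium onto the less hindered, methyl-bearing alkyne carbon) and iodinolysis with retention fix the E geometry of the future trisubstituted alkene.

**Step 6**
Reactants: 7 (2R,6R)-2-ethenyl-2,6-dimethylcyclohexan-1-one; 13 3-[(2E)-3-iodobut-2-en-1-yl]-1,2,4,5-tetramethoxybenzene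
Product: 15 (2R,6R)-2,6-dimethyl-2-[(3E)-3-methyl-5-(2,3,5,6-tetramethoxyphenyl)pent-3-en-1-yl]cyclohexan-1-one, via alkylborane 14 (not isolated)
Conditions: 9-BBN, THF, 0 → 23 °C; then 13, Pd(dppf)Cl2 (5 mol %), AsPh3, Cs2CO3, DMF–H2O, 23 °C
Reagents that add atoms: none
Why: Anti-Markovnikov hydroboration of the vinyl group by 9-BBN (much faster than reduction of the hindered ketone) and B-alkyl Suzuki–Miyaura coupling with the vinyl iodide with retention of the E geometry; no stereocentre is formed and the weak base at 23 °C does not epimerise C6.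

**Step 7**
Reactants: 15 (2R,6R)-2,6-dimethyl-2-[(3E)-3-methyl-5-(2,3,5,6-tetramethoxyphenyl)pent-3-en-1-yl]cyclohexan-1-one
Product: 16 3-{(2E)-5-[(1R,3R)-1,3-dimethyl-2-methylidenecyclohexyl]-3-methylpent-2-en-1-yl}-1,2,4,5-tetramethoxybenzene
Conditions: Tebbe reagent Cp2Ti(μ-Cl)(μ-CH2)AlMe2, pyridine, THF–toluene, −40 → 23 °C
Reagents that add atoms: Tebbe reagent Cp2Ti(μ-Cl)(μ-CH2)AlMe2 C[Al-]1(C)C[Ti]([Cl+]1)(C1C=CC=C1)C1C=CC=C1
Why: Tebbe methylenation (titanocene methylidene, [2+2] cycloaddition to the carbonyl, cycloreversion): the reagent is non-basic, so the enolisable C6 stereocentre survives, and it is reactive enough for a 2,2,6-trisubstituted cyclohexanone.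

**Step 8**
Reactants: 16 3-{(2E)-5-[(1R,3R)-1,3-dimethyl-2-methylidenecyclohexyl]-3-methylpent-2-en-1-yl}-1,2,4,5-tetramethoxybenzene
Product: 17 3-{(2E)-5-[(1R,3R)-1,3-dimethyl-2-methylidenecyclohexyl]-3-methylpent-2-en-1-yl}-2,5-dimethoxycyclohexa-2,5-diene-1,4-dione
Conditions: (NH4)2Ce(NO3)6 (2.5 equiv), MeCN–H2O 2:1, 0 °C, 20 min
Reagents that add atoms: water O
Why: Oxidative demethylation of a para-dimethoxyarene by the tetravalent cerium oxidant (two one-electron oxidations, attack of water, loss of methanol) gives the 2,5-dimethoxy-1,4-benzoquinone within minutes at 0 °C and leaves both alkenes and both stereocentres untouched.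

**Step 9**
Reactants: 17 3-{(2E)-5-[(1R,3R)-1,3-dimethyl-2-methylidenecyclohexyl]-3-methylpent-2-en-1-yl}-2,5-dimethoxycyclohexa-2,5-diene-1,4-dione
Product: 18 2-hydroxy-5-methoxy-3-{(2E)-5-[(1R,3R)-1,3-dimethyl-2-methylidenecyclohexyl]-3-methylpent-2-en-1-yl}cyclohexa-2,5-diene-1,4-dione
Conditions: KOH (2 M aq), MeOH, 23 → 50 °C; then 1 M HCl
Reagents that add atoms: potassium hydroxide [K+].[OH-]
Why: Addition–elimination (saponification of a vinylogous ester): hydroxide replaces the methoxy group that is flanked by the alkyl chain and twisted out of conjugation, as in the ilimaquinone series, and the reaction stops at the mono-hydroxyquinone because its anion is a deactivated vinylogous carboxylate.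

**Step 10**
Reactants: 18 2-hydroxy-5-methoxy-3-{(2E)-5-[(1R,3R)-1,3-dimethyl-2-methylidenecyclohexyl]-3-methylpent-2-en-1-yl}cyclohexa-2,5-diene-1,4-dione; 19 3-methylbutan-1-amine
Product: 20 metachromin H
Conditions: 19 (3 equiv), NaHCO3, EtOH–H2O, 23 °C
Reagents that add atoms: none
Why: Addition–elimination of the primary amine at the remaining vinylogous ester carbon C5 (the ionised 2-hydroxy group blocks the other side), the same exchange that converts ilimaquinone-type methoxyquinones into their amino congeners.

**Compound list**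
1 | cis-2,6-dimethylcyclohexan-1-one (meso, 2R,6S) | O=C1[C@H](C)CCC[C@@H]1C | starting material
2 | lithium (6R)-2,6-dimethylcyclohex-1-en-1-olate | [Li]OC1=C(C)CCC[C@H]1C | intermediate
3 | trimethyl{[(6R)-2,6-dimethylcyclohex-1-en-1-yl]oxy}silane | C[Si](C)(C)OC1=C(C)CCC[C@H]1C | intermediate
4 | (2R,6R)-2-chloro-2,6-dimethylcyclohexan-1-one | O=C1[C@H](C)CCC[C@]1(Cl)C | intermediate
5 | vinylmagnesium bromide | C=C[Mg]Br | starting material
6 | bromomagnesium (1S,2R,6R)-2-chloro-1-ethenyl-2,6-dimethylcyclohexan-1-olate | C=C[C@]1(O[Mg]Br)[C@H](C)CCC[C@]1(Cl)C | intermediate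
7 | (2R,6R)-2-ethenyl-2,6-dimethylcyclohexan-1-one | O=C1[C@H](C)CCC[C@]1(C)C=C | intermediate
8 | 1,2,4,5-tetramethoxybenzene | COc1cc(OC)c(OC)cc1OC | starting material
9 | 1-bromobut-2-yne | CC#CCBr | starting material
10 | (2,3,5,6-tetramethoxyphenyl)lithium | [Li]c1c(OC)c(OC)cc(OC)c1OC | intermediate
11 | 3-(but-2-yn-1-yl)-1,2,4,5-tetramethoxybenzene | CC#CCc1c(OC)c(OC)cc(OC)c1OC | intermediate
12 | chlorobis(cyclopentadienyl)[(2E)-4-(2,3,5,6-tetramethoxyphenyl)but-2-en-2-yl]zirconium | Cl[Zr](C1C=CC=C1)(C1C=CC=C1)/C(C)=C/Cc1c(OC)c(OC)cc(OC)c1OC | intermediate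
13 | 3-[(2E)-3-iodobut-2-en-1-yl]-1,2,4,5-tetramethoxybenzene | I/C(C)=C/Cc1c(OC)c(OC)cc(OC)c1OC | intermediate
14 | (2S,6R)-2-[2-(9-borabicyclo[3.3.1]nonan-9-yl)ethyl]-2,6-dimethylcyclohexan-1-one (same spatial arrangement as 7; the descriptor change is formal) | O=C1[C@H](C)CCC[C@]1(C)CCB1C2CCCC1CCC2 | intermediate
15 | (2R,6R)-2,6-dimethyl-2-[(3E)-3-methyl-5-(2,3,5,6-tetramethoxyphenyl)pent-3-en-1-yl]cyclohexan-1-one | O=C1[C@H](C)CCC[C@]1(C)CC/C(C)=C/Cc1c(OC)c(OC)cc(OC)c1OC | intermediate
16 | 3-{(2E)-5-[(1R,3R)-1,3-dimethyl-2-methylidenecyclohexyl]-3-methylpent-2-en-1-yl}-1,2,4,5-tetramethoxybenzene | C=C1[C@H](C)CCC[C@]1(C)CC/C(C)=C/Cc1c(OC)c(OC)cc(OC)c1OC | intermediate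
17 | 3-{(2E)-5-[(1R,3R)-1,3-dimethyl-2-methylidenecyclohexyl]-3-methylpent-2-en-1-yl}-2,5-dimethoxycyclohexa-2,5-diene-1,4-dione | C=C1[C@H](C)CCC[C@]1(C)CC/C(C)=C/CC1=C(OC)C(=O)C=C(OC)C1=O | intermediate
18 | 2-hydroxy-5-methoxy-3-{(2E)-5-[(1R,3R)-1,3-dimethyl-2-methylidenecyclohexyl]-3-methylpent-2-en-1-yl}cyclohexa-2,5-diene-1,4-dione | C=C1[C@H](C)CCC[C@]1(C)CC/C(C)=C/CC1=C(O)C(=O)C=C(OC)C1=O | intermediate
19 | 3-methylbutan-1-amine (isopentylamine) | CC(C)CCN | starting material
20 | metachromin H, 2-hydroxy-3-{(2E)-5-[(1R,3R)-1,3-dimethyl-2-methylidenecyclohexyl]-3-methylpent-2-en-1-yl}-5-[(3-methylbutyl)amino]cyclohexa-2,5-diene-1,4-dione | C=C1[C@H](C)CCC[C@]1(C)CC/C(C)=C/CC1=C(O)C(=O)C=C(NCCC(C)C)C1=O | target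

**Step count**
Total: 10 steps. Longest linear sequence: 8 steps (1, 2, 3, 6, 7, 8, 9, 10); the arene branch (4, 5) joins at step 6.

**The three steps most likely to fail, with fallbacks**

Step 3 carries the most risk. The Grignard reagent may enolise 4, add on the wrong face (which leads to an epoxide), or the ring bond may migrate in place of the vinyl group. The fallback is a normal-polarity vinylation on the mirror-image enol ether, with C6 corrected afterwards. It sets out from 1, which is desymmetrised with the (S,S)-amide and TMSCl to trimethyl{[(6S)-2,6-dimethylcyclohex-1-en-1-yl]oxy}silane F1. MeLi cleaves F1 to lithium (6S)-2,6-dimethylcyclohex-1-en-1-olate F2. Phenyl vinyl sulfoxide, a vinyl cation equivalent, is added; the enolate reacts anti to the C6 methyl, which here gives the 2R centre, in (2R,6S)-2,6-dimethyl-2-[2-(phenylsulfinyl)ethyl]cyclohexan-1-one F3. Heating F3 in toluene at 110 °C eliminates benzenesulfenic acid and gives (2R,6S)-2-ethenyl-2,6-dimethylcyclohexan-1-one F4. NaOMe in MeOH then epimerises C6; F4 and 7 form in roughly equal amounts, are separated by chromatography, F4 is recycled, and the route is rejoined at 7.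

Step 1 may give too low an ee, and any minor diastereomer from step 2 would erode it further. The fallback replaces asymmetric deprotonation by resolution. It sets out from 1, which is chlorinated with SO2Cl2 (1.0 equiv) in CH2Cl2. The HCl formed equilibrates C6, so a single racemic diastereomer results (axial Cl, both methyls equatorial): 4 together with its antipode (2S,6S)-2-chloro-2,6-dimethylcyclohexan-1-one F5. Preparative chromatography on a chiral stationary phase separates the two, and the route is rejoined at 4.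

Step 7 may stall on the hindered 2,2,6-trisubstituted ketone. The fallback is a two-stage Peterson olefination. It sets out from 15, to which Me3SiCH2Li with anhydrous CeCl3 (THF, −78 °C) adds to give (2R,6R)-2,6-dimethyl-2-[(3E)-3-methyl-5-(2,3,5,6-tetramethoxyphenyl)pent-3-en-1-yl]-1-[(trimethylsilyl)methyl]cyclohexan-1-ol F6 as a mixture of C1 epimers. KH in THF then eliminates trimethylsilanolate from either epimer, and the route is rejoined at 16.

**Further compounds**
F1 | step 3 | trimethyl{[(6S)-2,6-dimethylcyclohex-1-en-1-yl]oxy}silane | C[Si](C)(C)OC1=C(C)CCC[C@@H]1C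
F2 | step 3 | lithium (6S)-2,6-dimethylcyclohex-1-en-1-olate | [Li]OC1=C(C)CCC[C@@H]1C
F3 | step 3 | (2R,6S)-2,6-dimethyl-2-[2-(phenylsulfinyl)ethyl]cyclohexan-1-one | O=C1[C@@H](C)CCC[C@]1(C)CCS(=O)c1ccccc1
F4 | step 3 | (2R,6S)-2-ethenyl-2,6-dimethylcyclohexan-1-one | O=C1[C@@H](C)CCC[C@]1(C)C=C
F5 | step 1 | (2S,6S)-2-chloro-2,6-dimethylcyclohexan-1-one | O=C1[C@@H](C)CCC[C@@]1(Cl)C
F6 | step 7 | (2R,6R)-2,6-dimethyl-2-[(3E)-3-methyl-5-(2,3,5,6-tetramethoxyphenyl)pent-3-en-1-yl]-1-[(trimethylsilyl)methyl]cyclohexan-1-ol | C[Si](C)(C)CC1(O)[C@H](C)CCC[C@]1(C)CC/C(C)=C/Cc1c(OC)c(OC)cc(OC)c1OC
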